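**Strategy.** The bicyclic core is traced back to a monocyclic precursor: a 1,2,2-trimethylcyclopentane whose quaternary ring carbon bears an exocyclic (S)-CH(OMs) carbon, with a silyl enol ether further along the chain. On ionisation the ring CMe2 carbon shifts to the carbinol carbon with inversion. The cyclopentane thereby grows into the gem-dimethylcyclohexane ring (C4a, C5–C8, C8a, naphthalene numbering), exploiting the CMe2(C5)–CH(C4a)–C(CH3)(C8a) array of the target. The tertiary C8a cation is trapped by the enol ether, closing the second ring and fixing C4a, C8a and C1 from one catalysis-derived carbinol centre. The side-chain stereocentre is bought; the acid arrives by carbonylation.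

Key step: step 8

Remark on the chemistry: the ring quaternary carbon of 3, 6–9 and 12 is stereogenic but is carried as both configurations (3 and 6 racemic; 7–9 and 12 as pairs of epimers at that carbon, uniform at the carbinol carbon). It becomes a planar cation in step 8, so it is left undefined in the SMILES. Compounds 1, 4 and 10 are taken to be catalogue compounds.

**Step 1**
Reactants: 1 1-(2-methylcyclopent-1-en-1-yl)ethan-1-one
Product: 3 rac-1-(1,2,2-trimethylcyclopentyl)ethan-1-one, via lithium enolate 2 (not isolated)
Conditions: Me2CuLi, Et2O, −20 → 0 °C; then MeI, DMPU, 0 °C → rt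
Reagents that add atoms: lithium dimethylcuprate ([Li+].C[Cu-]C); iodomethane (CI)
Why: Tandem cuprate 1,4-addition/enolate alkylation: the Gilman reagent adds to the tetrasubstituted enone (as with pulegone-type enones) and the regiodefined enolate is C-methylated in the same flask; the new quaternary centre is racemic, which is harmless because it is erased in step 8.

**Step 2**
Reactants: 3 rac-1-(1,2,2-trimethylcyclopentyl)ethan-1-one; 4 2-bromo-N-methoxy-N-methylacetamide
Product: 6 rac-N-methoxy-N-methyl-4-oxo-4-(1,2,2-trimethylcyclopentyl)butanamide, via lithium enolate 5 (not isolated)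
Conditions: LDA, THF, −78 °C; then 4, −78 → 0 °C
Reagents that add atoms: none
Why: Enolate alkylation: the methyl group is the only enolisable position of 3, and its lithium enolate displaces the activated primary bromide of the α-bromo Weinreb amide to give the 1,4-dicarbonyl compound.

**Step 3**
Reactants: 6 rac-N-methoxy-N-methyl-4-oxo-4-(1,2,2-trimethylcyclopentyl)butanamide
Product: 7 (4S)-4-hydroxy-N-methoxy-N-methyl-4-(1,2,2-trimethylcyclopentyl)butanamide (both configurations at the ring quaternary carbon)
Conditions: (R)-2-methyl-CBS-oxazaborolidine (20 mol%), BH3·SMe2, THF, −20 → 0 °C; MeOH quench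
Reagents that add atoms: none
Why: Corey–Bakshi–Shibata reduction: a tert-alkyl/primary-alkyl ketone is the ideal large/small case (pinacolone type), so the (R)-catalyst should give the (S)-carbinol under catalyst control for both enantiomers of 6, while the Weinreb amide reacts more slowly with borane at this temperature.

**Step 4**
Reactants: 7 (4S)-4-hydroxy-N-methoxy-N-methyl-4-(1,2,2-trimethylcyclopentyl)butanamide
Product: 8 (1S)-4-[methoxy(methyl)amino]-4-oxo-1-(1,2,2-trimethylcyclopentyl)butyl methanesulfonate
Conditions: MsCl, Et3N, CH2Cl2, −20 → 0 °C; used promptly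
Reagents that add atoms: methanesulfonyl chloride (CS(=O)(=O)Cl)
Why: Sulfonylation through the sulfene tolerates the hindered neopentyl-type secondary alcohol and does not touch the C–O bond, so the (S) configuration is kept.

**Step 5**
Reactants: 8 (1S)-4-[methoxy(methyl)amino]-4-oxo-1-(1,2,2-trimethylcyclopentyl)butyl methanesulfonate
Product: 9 (1S)-4-oxo-1-(1,2,2-trimethylcyclopentyl)hex-5-en-1-yl methanesulfonate
Conditions: CH2=CHMgBr, THF, −78 → −20 °C; inverse quench into cold 1 M HCl
Reagents that add atoms: vinylmagnesium bromide (C=C[Mg]Br)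
Why: Weinreb ketone synthesis: the chelated tetrahedral adduct prevents over-addition, the neopentyl-type mesylate cannot undergo SN2 displacement, and the acidic inverse quench keeps the released amine from adding to the vinyl ketone.

**Step 6**
Reactants: 10 (S)-3-bromo-2-methylpropan-1-ol
Product: 11 (S)-3-bromo-2-methylpropyl 2-methylpropanoate
Conditions: i-PrCOCl, Et3N, DMAP (cat.), CH2Cl2, 0 °C
Reagents that add atoms: 2-methylpropanoyl chloride (CC(C)C(=O)Cl)
Why: Plain O-acylation of the primary alcohol; the purchased stereocentre is not involved and later becomes the (R)-configured side-chain carbon of the target (same spatial arrangement, changed CIP priorities).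

**Step 7**
Reactants: 9 (1S)-4-oxo-1-(1,2,2-trimethylcyclopentyl)hex-5-en-1-yl methanesulfonate; 11 (S)-3-bromo-2-methylpropyl 2-methylpropanoate
Product: 12 (2R,5Z,9S)-2-methyl-9-(methylsulfonyloxy)-6-(triethylsilyloxy)-9-(1,2,2-trimethylcyclopentyl)non-5-en-1-yl 2-methylpropanoate (5Z isomer shown; any 5E isomer is carried along)
Conditions: NiCl2·glyme (10 mol%), terpyridine ligand (10 mol%), Mn powder, Et3SiCl, DMF, 25 °C
Reagents that add atoms: chlorotriethylsilane (CC[Si](Cl)(CC)CC)
Why: Nickel-catalysed reductive conjugate addition of an alkyl bromide to an enone with chlorosilane trapping forms the C–C bond at the enone β-carbon and delivers the silyl enol ether regiospecifically on that side, tolerating the ester and the sterically shielded secondary mesylate.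

**Step 8**
Reactants: 12 (2R,5Z,9S)-2-methyl-9-(methylsulfonyloxy)-6-(triethylsilyloxy)-9-(1,2,2-trimethylcyclopentyl)non-5-en-1-yl 2-methylpropanoate
Product: 14 (2R)-2-methyl-4-[(1R,4aS,8aS)-5,5,8a-trimethyl-2-oxodecahydronaphthalen-1-yl]butyl 2-methylpropanoate, via tertiary cyclohexyl cation 13 (not isolated)
Conditions: (CF3)2CHOH (0.02 M), 2,6-lutidine (3 equiv), 0 °C → rt; then DBU, PhMe, 60 °C (equilibration of C1)
Reagents that add atoms: none
Why: In the ionising, non-nucleophilic solvent the secondary mesylate departs with assistance from the antiperiplanar ring bond, so the CMe2 ring carbon migrates from the quaternary ring carbon to the carbinol carbon (Wagner–Meerwein 1,2-shift, cyclopentylcarbinyl → cyclohexyl), enlarging the five-membered ring to the gem-dimethylcyclohexane and leaving tertiary cation 13 at the future C8a. The closest known reaction types are the solvolytic ring expansion of (1-methylcyclopentyl)carbinyl sulfonates and the cation–olefin cyclisation of 2,6,6-trimethylcyclohexyl cations to drimane-type trans-decalins, here terminated by a silyl enol ether. The ketone-bearing ring closes by 6-endo attack of the enol ether carbon on the C8a cation, whereas the gem-dimethyl ring is not closed but arises from the 1,2-shift. C4a is set by inversion at the (S)-carbinol carbon (migration anti to the leaving group); C8a by a chair-like transition state with the tether equatorial at C4a (trans fusion); C1 by the Z enol ether in that chair (side chain equatorial) and, being α to the ketone, by the final base equilibration. The step needs migration of CMe2 rather than of the ring CH2 or the methyl group, which the far higher migratory aptitude of a tertiary alkyl carbon and the relief of cyclopentane strain should secure, and it needs C- rather than O-capture, which the silyl enol ether and hydrogen bonding of the solvent to oxygen lone pairs should secure. The configuration of the ring quaternary carbon of 12 is irrelevant because that carbon becomes planar.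

**Step 9**
Reactants: 14 (2R)-2-methyl-4-[(1R,4aS,8aS)-5,5,8a-trimethyl-2-oxodecahydronaphthalen-1-yl]butyl 2-methylpropanoate
Product: 16 (2R)-2-methyl-4-[(1R,4aS,8aS)-5,5,8a-trimethyl-2-(trifluoromethylsulfonyloxy)-1,4,4a,5,6,7,8,8a-octahydronaphthalen-1-yl]butyl 2-methylpropanoate, via potassium enolate 15 (not isolated)
Conditions: KHMDS (1.05 equiv), THF, −78 °C; then PhNTf2, −78 → 0 °C
Reagents that add atoms: N-phenylbis(trifluoromethanesulfonimide) (O=S(=O)(N(c1ccccc1)S(=O)(=O)C(F)(F)F)C(F)(F)F)
Why: Kinetic deprotonation occurs at the unhindered C3 methylene rather than at the tertiary C1–H next to quaternary C8a or at the less acidic ester α-H, and O-triflation fixes the C2=C3 double bond without touching C1.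

**Step 10**
Reactants: 16 (2R)-2-methyl-4-[(1R,4aS,8aS)-5,5,8a-trimethyl-2-(trifluoromethylsulfonyloxy)-1,4,4a,5,6,7,8,8a-octahydronaphthalen-1-yl]butyl 2-methylpropanoate
Product: 17 (1R,4aS,8aS)-5,5,8a-trimethyl-1-[(3R)-3-methyl-4-(2-methylpropanoyloxy)butyl]-1,4,4a,5,6,7,8,8a-octahydronaphthalene-2-carboxylic acid (CNP0323283.1)
Conditions: Pd(OAc)2 (5 mol%), dppf (6 mol%), CO (1 atm), Et3N, DMF/H2O, 60 °C; acidic work-up
Reagents that add atoms: carbon monoxide ([C-]#[O+]); water (O)
Why: Palladium-catalysed hydroxycarbonylation of an enol triflate (oxidative addition, CO insertion, hydrolysis of the acyl-palladium) gives the α,β-unsaturated acid directly, leaving the isobutyrate and all stereocentres untouched.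

**Compound list**
1 | 1-(2-methylcyclopent-1-en-1-yl)ethan-1-one | CC(=O)C1=C(C)CCC1 | starting material
2 | lithium 1-(2,2-dimethylcyclopentylidene)ethan-1-olate | [Li+].CC([O-])=C1CCCC1(C)C | intermediate
3 | rac-1-(1,2,2-trimethylcyclopentyl)ethan-1-one | CC(=O)C1(C)CCCC1(C)C | intermediate
4 | 2-bromo-N-methoxy-N-methylacetamide | CON(C)C(=O)CBr | starting material
5 | lithium 1-(1,2,2-trimethylcyclopentyl)ethen-1-olate | [Li+].C=C([O-])C1(C)CCCC1(C)C | intermediate
6 | rac-N-methoxy-N-methyl-4-oxo-4-(1,2,2-trimethylcyclopentyl)butanamide | CON(C)C(=O)CCC(=O)C1(C)CCCC1(C)C | intermediate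
7 | (4S)-4-hydroxy-N-methoxy-N-methyl-4-(1,2,2-trimethylcyclopentyl)butanamide | CON(C)C(=O)CC[C@H](O)C1(C)CCCC1(C)C | intermediate
8 | (1S)-4-[methoxy(methyl)amino]-4-oxo-1-(1,2,2-trimethylcyclopentyl)butyl methanesulfonate | CON(C)C(=O)CC[C@H](OS(C)(=O)=O)C1(C)CCCC1(C)C | intermediate
9 | (1S)-4-oxo-1-(1,2,2-trimethylcyclopentyl)hex-5-en-1-yl methanesulfonate | C=CC(=O)CC[C@H](OS(C)(=O)=O)C1(C)CCCC1(C)C | intermediate
10 | (S)-3-bromo-2-methylpropan-1-ol | OC[C@H](C)CBr | starting material
11 | (S)-3-bromo-2-methylpropyl 2-methylpropanoate | CC(C)C(=O)OC[C@H](C)CBr | intermediate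
12 | (2R,5Z,9S)-2-methyl-9-(methylsulfonyloxy)-6-(triethylsilyloxy)-9-(1,2,2-trimethylcyclopentyl)non-5-en-1-yl 2-methylpropanoate | CC(C)C(=O)OC[C@H](C)CC/C=C(\O[Si](CC)(CC)CC)CC[C@H](OS(C)(=O)=O)C1(C)CCCC1(C)C | intermediate
13 | 1,3,3-trimethyl-2-substituted cyclohexan-1-ylium ion (ring CH configured as C4a of the target; chain carries the Z silyl enol ether and the ester) | CC(C)C(=O)OC[C@H](C)CC/C=C(\O[Si](CC)(CC)CC)CC[C@@H]1[C+](C)CCCC1(C)C | intermediate
14 | (2R)-2-methyl-4-[(1R,4aS,8aS)-5,5,8a-trimethyl-2-oxodecahydronaphthalen-1-yl]butyl 2-methylpropanoate | CC(C)C(=O)OC[C@H](C)CC[C@H]1C(=O)CC[C@H]2C(C)(C)CCC[C@]12C | intermediate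
15 | potassium enolate of 14 (C2=C3) | [K+].CC(C)C(=O)OC[C@H](C)CC[C@H]1C([O-])=CC[C@H]2C(C)(C)CCC[C@]12C | intermediate
16 | (2R)-2-methyl-4-[(1R,4aS,8aS)-5,5,8a-trimethyl-2-(trifluoromethylsulfonyloxy)-1,4,4a,5,6,7,8,8a-octahydronaphthalen-1-yl]butyl 2-methylpropanoate | CC(C)C(=O)OC[C@H](C)CC[C@H]1C(OS(=O)(=O)C(F)(F)F)=CC[C@H]2C(C)(C)CCC[C@]12C | intermediate
17 | (1R,4aS,8aS)-5,5,8a-trimethyl-1-[(3R)-3-methyl-4-(2-methylpropanoyloxy)butyl]-1,4,4a,5,6,7,8,8a-octahydronaphthalene-2-carboxylic acid | CC(C)C(=O)OC[C@H](C)CC[C@H]1C(C(=O)O)=CC[C@H]2C(C)(C)CCC[C@]12C | target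

**Step count.** Total: 10 steps. Longest linear sequence: 9 steps (1–5, 7–10); step 6 is the side branch.

**Steps most likely to fail**

Step 8. The silyl group may be lost before ionisation, so that the cation is captured at oxygen. The cation may also lose a proton before ring closure, or close to the cis-fused ring. The fallback separates ring enlargement from ring closure and sets out from 8. Buffered solvolysis of 8 in (CF3)2CHOH should effect the same 1,2-shift with capture of the cation by the amide oxygen, giving after aqueous work-up the lactone (4aS)-5,5,8a-trimethyloctahydro-2H-chromen-2-one F1. Mono-addition of vinylmagnesium bromide at −78 °C should give 5-[(1S)-2-hydroxy-2,6,6-trimethylcyclohexyl]pent-1-en-3-one F2. Reductive conjugate addition with 11 and Et3SiCl as in step 7 should give (2R,5Z)-8-[(1S)-2-hydroxy-2,6,6-trimethylcyclohexyl]-2-methyl-6-(triethylsilyloxy)oct-5-en-1-yl 2-methylpropanoate F3. SnCl4 in CH2Cl2 at −78 °C then ionises the tertiary alcohol to cation 13 under Mukaiyama-type conditions, as known for monocyclic 2,6,6-trimethylcyclohexyl precursors. After the DBU equilibration the route is rejoined at 14.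

Step 7. The vinyl ketone may oligomerise under the reducing conditions, low-valent nickel may attack the sulfonate, and the enol ether geometry may be poorly controlled. The fallback forms the enone double bond instead of the bond at the β-carbon and sets out from 9 and 11. Nickel-catalysed reductive vinylation of 11 with vinyl bromide (NiI2, 4,4'-di-tert-butyl-2,2'-bipyridine, Zn, DMA) should give (2R)-2-methylpent-4-en-1-yl 2-methylpropanoate F4. Cross-metathesis of F4 with 9 (second-generation Grubbs catalyst, CH2Cl2, 40 °C) should give (2R,4E,9S)-2-methyl-9-(methylsulfonyloxy)-6-oxo-9-(1,2,2-trimethylcyclopentyl)non-4-en-1-yl 2-methylpropanoate F5. 1,4-Hydrosilylation with Et3SiH and RhCl(PPh3)3 should then give the Z silyl enol ether, rejoining the route at 12.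

Step 3. Hydride transfer to the doubly neopentyl ketone may be slow, so that borane attacks the amide, and catalyst control may be incomplete for one enantiomer of the racemic ketone. The fallback sets the centre at the ester level by hydrogenation and sets out from 3. Alkylation of its enolate with methyl bromoacetate should give methyl 4-oxo-4-(1,2,2-trimethylcyclopentyl)butanoate F6. Noyori-type asymmetric hydrogenation with a Ru(II)–TolBINAP/α-picolylamine catalyst made for tert-alkyl ketones (catalyst enantiomer chosen to give the (S)-carbinol), followed by acid-induced lactonisation, should give (5S)-5-(1,2,2-trimethylcyclopentyl)oxolan-2-one F7, which can be purified at this stage. Aminolysis with MeNHOMe·HCl/Me2AlCl rejoins the route at 7.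

**Further compounds**
F1 | step 8 | (4aS)-5,5,8a-trimethyloctahydro-2H-chromen-2-one (either configuration at C8a) | O=C1CC[C@H]2C(C)(C)CCCC2(C)O1
F2 | step 8 | 5-[(1S)-2-hydroxy-2,6,6-trimethylcyclohexyl]pent-1-en-3-one | C=CC(=O)CC[C@H]1C(C)(C)CCCC1(C)O
F3 | step 8 | (2R,5Z)-8-[(1S)-2-hydroxy-2,6,6-trimethylcyclohexyl]-2-methyl-6-(triethylsilyloxy)oct-5-en-1-yl 2-methylpropanoate | CC(C)C(=O)OC[C@H](C)CC/C=C(\O[Si](CC)(CC)CC)CC[C@H]1C(C)(C)CCCC1(C)O
F4 | step 7 | (2R)-2-methylpent-4-en-1-yl 2-methylpropanoate | CC(C)C(=O)OC[C@H](C)CC=C
F5 | step 7 | (2R,4E,9S)-2-methyl-9-(methylsulfonyloxy)-6-oxo-9-(1,2,2-trimethylcyclopentyl)non-4-en-1-yl 2-methylpropanoate | CC(C)C(=O)OC[C@H](C)C/C=C/C(=O)CC[C@H](OS(C)(=O)=O)C1(C)CCCC1(C)C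
F6 | step 3 | methyl 4-oxo-4-(1,2,2-trimethylcyclopentyl)butanoate | COC(=O)CCC(=O)C1(C)CCCC1(C)C
F7 | step 3 | (5S)-5-(1,2,2-trimethylcyclopentyl)oxolan-2-one | O=C1CC[C@@H](C2(C)CCCC2(C)C)O1
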